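## Retrosynthetic overview
1. The last step removes two benzyl ethers. Ring C (the 4-methoxy-2-pyrone, formed last) comes from O-methylation of a 4-hydroxy-2-pyrone, itself made by acylketene cyclisation of an aryl keto-dioxinone.
2. The keto-dioxinone comes from a vinylogous Mukaiyama aldol and oxidation on a C6 aldehyde. That aldehyde comes from a C6 bromide by Stille vinylation and Lemieux–Johnson cleavage.
3. The only stereocentre, C4, comes from a rhodium/(R)-SEGPHOS-catalysed 1,4-addition of 4-(benzyloxy)phenylboronic acid to a flat 6-bromocoumarin.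
4. Ring B (the lactone, formed first) comes from a Wittig–lactonisation of a salicylaldehyde.
5. Ring A is bought as orsellinaldehyde. A vanadium-dependent haloperoxidase installs the C–Br bond, giving ring A two orthogonal handles: CHO for ring B and C4, Br for ring C. Ring order: A (bought), B, C.

Assumption: the stereodescriptor of the SMILES is read as (4R), and the recombinant haloperoxidase counts as a catalyst, not as a starting material.

## Route

Step 1
Reactants: 1 2,4-dihydroxy-6-methylbenzaldehyde (orsellinaldehyde)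
Product: 2 3-bromo-4,6-dihydroxy-2-methylbenzaldehyde
Conditions: vanadium-dependent haloperoxidase (chloroperoxidase of Curvularia inaequalis, 0.1 µM), Na3VO4 (50 µM), KBr (1.0 equiv), H2O2 (1.05 equiv, slow feed), citrate buffer pH 5/t-BuOH 4:1, 25 °C
Reagents that add atoms: potassium bromide, [K+].[Br-]
Why: The haloperoxidase turns bromide and H2O2 into a low, steady level of HOBr, electrophilic aromatic bromination then takes the position para to the hydrogen-bonded 2-OH and ortho to the 4-OH (next to the methyl group, the site at which 6-alkylresorcinol carbonyl compounds are halogenated), and the single equivalent of bromide stops the reaction at the monobromide.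

Step 2
Reactants: 2 3-bromo-4,6-dihydroxy-2-methylbenzaldehyde
Product: 3 4-(benzyloxy)-3-bromo-6-hydroxy-2-methylbenzaldehyde
Conditions: BnBr (1.05 equiv), K2CO3 (1.0 equiv), acetone, rt
Reagents that add atoms: benzyl bromide, BrCc1ccccc1
Why: In this Williamson ether synthesis only the more acidic OH para to the aldehyde is alkylated, because the ortho OH is tied up in a hydrogen bond to the carbonyl group.

Step 3
Reactants: 3 4-(benzyloxy)-3-bromo-6-hydroxy-2-methylbenzaldehyde
Product: 5 7-(benzyloxy)-6-bromo-5-methyl-2H-chromen-2-one, via hydroxycinnamate ester 4 (not isolated)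
Conditions: Ph3P=CHCO2Et (1.3 equiv), N,N-diethylaniline, reflux
Reagents that add atoms: ethyl (triphenylphosphoranylidene)acetate, CCOC(=O)C=P(c1ccccc1)(c1ccccc1)c1ccccc1
Why: The Wittig olefination gives the o-hydroxycinnamate, which at reflux equilibrates from E to Z and lactonises with loss of ethanol (tandem Wittig–lactonisation coumarin synthesis).

Step 4
Reactants: 5 7-(benzyloxy)-6-bromo-5-methyl-2H-chromen-2-one; 6 4-(benzyloxy)phenylboronic acid
Product: 7 (4R)-7-(benzyloxy)-4-[4-(benzyloxy)phenyl]-6-bromo-5-methylchroman-2-one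
Conditions: Rh(acac)(C2H4)2 (3 mol %), (R)-SEGPHOS (3.3 mol %), 6 (4 equiv, in portions), dioxane/H2O 10:1, 60 °C; one recrystallisation
Reagents that add atoms: none
Why: In this Hayashi–Miyaura asymmetric 1,4-addition the aryl–rhodium species held by (R)-SEGPHOS inserts the planar coumarin C3=C4 bond from one face only, a facial sense that gives (R)-4-arylchroman-2-ones from simple coumarins in very high ee and gives (4R) here because the priority order (C4a, aryl, CH2, H) is the same.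

Step 5
Reactants: 7 (4R)-7-(benzyloxy)-4-[4-(benzyloxy)phenyl]-6-bromo-5-methylchroman-2-one
Product: 8 (4R)-7-(benzyloxy)-4-[4-(benzyloxy)phenyl]-6-ethenyl-5-methylchroman-2-one
Conditions: Bu3SnCH=CH2 (1.3 equiv), Pd2(dba)3 (2.5 mol %), P(t-Bu)3 (10 mol %), CsF (2.2 equiv), dioxane, 80 °C
Reagents that add atoms: tributyl(vinyl)stannane, C=C[Sn](CCCC)(CCCC)CCCC
Why: In this Stille coupling the bulky, electron-rich phosphine gives a monoligated zerovalent palladium that inserts even into di-ortho-substituted aryl bromides, fluoride activates the stannane, and the water-free, alkoxide-free medium spares the lactone and C4.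

Step 6
Reactants: 8 (4R)-7-(benzyloxy)-4-[4-(benzyloxy)phenyl]-6-ethenyl-5-methylchroman-2-one
Product: 10 (4R)-7-(benzyloxy)-4-[4-(benzyloxy)phenyl]-5-methyl-2-oxochroman-6-carbaldehyde, via vicinal diol 9 (not isolated)
Conditions: OsO4 (2 mol %), NaIO4 (4 equiv), 2,6-lutidine (2 equiv), dioxane/H2O 3:1, rt
Reagents that add atoms: osmium tetroxide, O=[Os](=O)(=O)=O; sodium periodate, [Na+].[O-]I(=O)(=O)=O
Why: In this Lemieux–Johnson oxidation catalytic OsO4 dihydroxylates the only alkene and NaIO4 cleaves the diol to the aryl aldehyde at near-neutral pH, so the lactone and the benzyl ethers are untouched.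

Step 7
Reactants: 11 2,2,6-trimethyl-4H-1,3-dioxin-4-one
Product: 13 [(2,2-dimethyl-6-methylidene-6H-1,3-dioxin-4-yl)oxy]trimethylsilane, via lithium dienolate 12 (not isolated)
Conditions: LiN(i-Pr)2 (1.1 equiv), THF, −78 °C; Me3SiCl (1.2 equiv), −78 °C to rt
Reagents that add atoms: chlorotrimethylsilane, C[Si](C)(C)Cl
Why: Kinetic gamma-deprotonation of the vinylogous ester followed by O-silylation of the dienolate gives the cross-conjugated silyl dienol ether (silyl ketene acetal formation).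

Step 8
Reactants: 10 (4R)-7-(benzyloxy)-4-[4-(benzyloxy)phenyl]-5-methyl-2-oxochroman-6-carbaldehyde; 13 [(2,2-dimethyl-6-methylidene-6H-1,3-dioxin-4-yl)oxy]trimethylsilane
Product: 15 6-{2-[(4R)-7-(benzyloxy)-4-[4-(benzyloxy)phenyl]-5-methyl-2-oxochroman-6-yl]-2-hydroxyethyl}-2,2-dimethyl-4H-1,3-dioxin-4-one, via difluoroboron aldolate 14 (not isolated)
Conditions: 13 (1.5 equiv), BF3·OEt2 (1.2 equiv), CH2Cl2, −78 °C; aq NaHCO3
Reagents that add atoms: none
Why: In this vinylogous Mukaiyama aldol addition BF3 activates the hindered aldehyde and the dienol ether attacks through its terminal carbon under non-basic conditions that leave the aryl lactone alone, and the new carbinol centre forms as a mixture that does not matter because the next step removes it.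

Step 9
Reactants: 15 6-{2-[(4R)-7-(benzyloxy)-4-[4-(benzyloxy)phenyl]-5-methyl-2-oxochroman-6-yl]-2-hydroxyethyl}-2,2-dimethyl-4H-1,3-dioxin-4-one
Product: 16 6-{2-[(4R)-7-(benzyloxy)-4-[4-(benzyloxy)phenyl]-5-methyl-2-oxochroman-6-yl]-2-oxoethyl}-2,2-dimethyl-4H-1,3-dioxin-4-one
Conditions: Dess–Martin periodinane (1.3 equiv), CH2Cl2, rt
Reagents that add atoms: none
Why: The Dess–Martin oxidation turns the hindered benzylic carbinol into the aryl ketone under neutral conditions, erases the extra stereocentre and does not touch C4.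

Step 10
Reactants: 16 6-{2-[(4R)-7-(benzyloxy)-4-[4-(benzyloxy)phenyl]-5-methyl-2-oxochroman-6-yl]-2-oxoethyl}-2,2-dimethyl-4H-1,3-dioxin-4-one
Product: 18 (4R)-7-(benzyloxy)-4-[4-(benzyloxy)phenyl]-6-(4-hydroxy-2-oxo-2H-pyran-6-yl)-5-methylchroman-2-one, via acylketene 17 (not isolated)
Conditions: toluene, 110 °C, 1 h
Reagents that add atoms: none
Why: Thermal retro-[4+2] loss of acetone from the dioxinone gives an acylketene, which the enol oxygen of the neighbouring aryl ketone traps intramolecularly to close the 4-hydroxy-2-pyrone (acylketene cyclisation).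

Step 11
Reactants: 18 (4R)-7-(benzyloxy)-4-[4-(benzyloxy)phenyl]-6-(4-hydroxy-2-oxo-2H-pyran-6-yl)-5-methylchroman-2-one
Product: 19 (4R)-7-(benzyloxy)-4-[4-(benzyloxy)phenyl]-6-(4-methoxy-2-oxo-2H-pyran-6-yl)-5-methylchroman-2-one
Conditions: Me2SO4 (1.2 equiv), K2CO3 (1.1 equiv), dry acetone, rt to 40 °C
Reagents that add atoms: dimethyl sulfate, COS(=O)(=O)OC
Why: The vinylogous-acid OH (pKa about 5) is the only acidic site, and its O-alkylation with the hard electrophile Me2SO4 gives the 4-methoxy-2-pyrone rather than the 2-methoxy-4-pyrone.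

Step 12
Reactants: 19 (4R)-7-(benzyloxy)-4-[4-(benzyloxy)phenyl]-6-(4-methoxy-2-oxo-2H-pyran-6-yl)-5-methylchroman-2-one
Product: 20 (4R)-7-hydroxy-4-(4-hydroxyphenyl)-6-(4-methoxy-2-oxo-2H-pyran-6-yl)-5-methylchroman-2-one
Conditions: H2 (1 atm), 10% Pd/C, EtOAc/THF 1:1, rt
Reagents that add atoms: none
Why: Catalytic hydrogenolysis cleaves both benzylic C–O bonds at 1 atm, while the push–pull 4-methoxy-2-pyrone, the lactone and the C4 stereocentre stay as they are.

## Compound list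
1 | 2,4-dihydroxy-6-methylbenzaldehyde (orsellinaldehyde) | Cc1cc(O)cc(O)c1C=O | starting material
2 | 3-bromo-4,6-dihydroxy-2-methylbenzaldehyde | Cc1c(Br)c(O)cc(O)c1C=O | intermediate
3 | 4-(benzyloxy)-3-bromo-6-hydroxy-2-methylbenzaldehyde | Cc1c(Br)c(OCc2ccccc2)cc(O)c1C=O | intermediate
4 | ethyl 3-[4-(benzyloxy)-3-bromo-6-hydroxy-2-methylphenyl]prop-2-enoate (E/Z, not isolated) | CCOC(=O)C=Cc1c(C)c(Br)c(OCc2ccccc2)cc1O | intermediate
5 | 7-(benzyloxy)-6-bromo-5-methyl-2H-chromen-2-one | Cc1c(Br)c(OCc2ccccc2)cc2oc(=O)ccc12 | intermediate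
6 | 4-(benzyloxy)phenylboronic acid | OB(O)c1ccc(OCc2ccccc2)cc1 | starting material
7 | (4R)-7-(benzyloxy)-4-[4-(benzyloxy)phenyl]-6-bromo-5-methylchroman-2-one | Brc1c(OCc2ccccc2)cc2c(c1C)[C@@H](c1ccc(OCc3ccccc3)cc1)CC(=O)O2 | intermediate
8 | (4R)-7-(benzyloxy)-4-[4-(benzyloxy)phenyl]-6-ethenyl-5-methylchroman-2-one | C=Cc1c(OCc2ccccc2)cc2c(c1C)[C@@H](c1ccc(OCc3ccccc3)cc1)CC(=O)O2 | intermediate
9 | (4R)-7-(benzyloxy)-4-[4-(benzyloxy)phenyl]-6-(1,2-dihydroxyethyl)-5-methylchroman-2-one (both carbinol epimers, not isolated) | OCC(O)c1c(OCc2ccccc2)cc2c(c1C)[C@@H](c1ccc(OCc3ccccc3)cc1)CC(=O)O2 | intermediate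
10 | (4R)-7-(benzyloxy)-4-[4-(benzyloxy)phenyl]-5-methyl-2-oxochroman-6-carbaldehyde | O=Cc1c(OCc2ccccc2)cc2c(c1C)[C@@H](c1ccc(OCc3ccccc3)cc1)CC(=O)O2 | intermediate
11 | 2,2,6-trimethyl-4H-1,3-dioxin-4-one | CC1=CC(=O)OC(C)(C)O1 | starting material
12 | lithium 2,2-dimethyl-6-methylidene-6H-1,3-dioxin-4-olate (not isolated) | [Li+].C=C1C=C([O-])OC(C)(C)O1 | intermediate
13 | [(2,2-dimethyl-6-methylidene-6H-1,3-dioxin-4-yl)oxy]trimethylsilane | C=C1C=C(O[Si](C)(C)C)OC(C)(C)O1 | intermediate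
14 | O-difluoroboryl derivative of 15 (both carbinol epimers, not isolated) | CC1(C)OC(=O)C=C(CC(OB(F)F)c2c(OCc3ccccc3)cc3c(c2C)[C@@H](c2ccc(OCc4ccccc4)cc2)CC(=O)O3)O1 | intermediate
15 | 6-{2-[(4R)-7-(benzyloxy)-4-[4-(benzyloxy)phenyl]-5-methyl-2-oxochroman-6-yl]-2-hydroxyethyl}-2,2-dimethyl-4H-1,3-dioxin-4-one (both carbinol epimers) | CC1(C)OC(=O)C=C(CC(O)c2c(OCc3ccccc3)cc3c(c2C)[C@@H](c2ccc(OCc4ccccc4)cc2)CC(=O)O3)O1 | intermediate
16 | 6-{2-[(4R)-7-(benzyloxy)-4-[4-(benzyloxy)phenyl]-5-methyl-2-oxochroman-6-yl]-2-oxoethyl}-2,2-dimethyl-4H-1,3-dioxin-4-one | CC1(C)OC(=O)C=C(CC(=O)c2c(OCc3ccccc3)cc3c(c2C)[C@@H](c2ccc(OCc4ccccc4)cc2)CC(=O)O3)O1 | intermediate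
17 | 5-[(4R)-7-(benzyloxy)-4-[4-(benzyloxy)phenyl]-5-methyl-2-oxochroman-6-yl]-3,5-dioxopent-1-en-1-one (acylketene, not isolated) | O=C=CC(=O)CC(=O)c1c(OCc2ccccc2)cc2c(c1C)[C@@H](c1ccc(OCc3ccccc3)cc1)CC(=O)O2 | intermediate
18 | (4R)-7-(benzyloxy)-4-[4-(benzyloxy)phenyl]-6-(4-hydroxy-2-oxo-2H-pyran-6-yl)-5-methylchroman-2-one | Oc1cc(-c2c(OCc3ccccc3)cc3c(c2C)[C@@H](c2ccc(OCc4ccccc4)cc2)CC(=O)O3)oc(=O)c1 | intermediate
19 | (4R)-7-(benzyloxy)-4-[4-(benzyloxy)phenyl]-6-(4-methoxy-2-oxo-2H-pyran-6-yl)-5-methylchroman-2-one | COc1cc(-c2c(OCc3ccccc3)cc3c(c2C)[C@@H](c2ccc(OCc4ccccc4)cc2)CC(=O)O3)oc(=O)c1 | intermediate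
20 | (4R)-7-hydroxy-4-(4-hydroxyphenyl)-6-(4-methoxy-2-oxo-2H-pyran-6-yl)-5-methylchroman-2-one (CNP0207475.1) | COc1cc(-c2c(O)cc3c(c2C)[C@@H](c2ccc(O)cc2)CC(=O)O3)oc(=O)c1 | target

## Summary
Total step count: 12.
Longest linear sequence: 11 steps (1 to 20 through steps 1–6 and 8–12). Step 7 is a one-step side branch.

Three steps most likely to fail:

**Step 4.** Aryl transfer to C4 beside the peri methyl group may lose out to protodeboronation of 6. The fallback separates bond formation from stereo-induction and sets out from 5. An oxidative Heck arylation of 5 with 6 (Pd(OAc)2, 1,10-phenanthroline, O2, DMF, 100 °C) can be forced, because no selectivity is at stake. It gives 7-(benzyloxy)-4-[4-(benzyloxy)phenyl]-6-bromo-5-methyl-2H-chromen-2-one F1. A copper hydride-catalysed asymmetric 1,4-hydroboration follows (CuCl, NaOt-Bu, DTBM-SEGPHOS, pinacolborane, toluene, rt). This brings a small hydride rather than an aryl group to the crowded carbon and gives the boron enolate (4R)-4H-chromen-2-yl pinacol borate F2. Aqueous work-up of F2 gives 7, where the route is rejoined. The ligand antipode that gives (4R) has to be fixed in a test run by chiral HPLC.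

**Step 5.** Oxidative addition into a bromide flanked by CH3 and OBn is slow, and fluoride at 80 °C may attack the lactone. The fallback replaces palladium by halogen–lithium exchange on a masked lactone and sets out from 7. Reduction with i-Bu2AlH (CH2Cl2, −78 °C) gives the lactol (4R)-7-(benzyloxy)-4-[4-(benzyloxy)phenyl]-6-bromo-5-methylchroman-2-ol F3. MeOH with pyridinium tosylate gives the methyl acetal (4R)-7-(benzyloxy)-4-[4-(benzyloxy)phenyl]-6-bromo-2-methoxy-5-methylchromane F4. n-BuLi (THF, −78 °C) gives the C6 aryllithium F5, and DMF traps it as the acetal aldehyde F6. Treatment with 1 M HCl/THF frees the lactol aldehyde F7. TEMPO/PhI(OAc)2 then oxidises only the lactol, giving 10, where the route is rejoined.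

**Step 8.** The di-ortho-substituted, electron-rich aldehyde may add slowly, and the benzylic aldolate may ionise under BF3. The fallback builds ring C from a methyl ketone and a three-carbon unit, so no carbinol is needed; it sets out from 8. A Wacker–Tsuji oxidation (PdCl2, CuCl, O2, DMF/H2O) gives (4R)-6-acetyl-7-(benzyloxy)-4-[4-(benzyloxy)phenyl]-5-methylchroman-2-one F8. Me3SiOTf/Et3N (CH2Cl2, 0 °C) gives its trimethylsilyl enol ether F9. Malonyl dichloride (Et2O, −78 °C to rt) C-acylates the enol ether and closes the pyrone directly to 18, where the route is rejoined.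

## Further compounds
F1 | step 4 | 7-(benzyloxy)-4-[4-(benzyloxy)phenyl]-6-bromo-5-methyl-2H-chromen-2-one | Cc1c(Br)c(OCc2ccccc2)cc2oc(=O)cc(-c3ccc(OCc4ccccc4)cc3)c12
F2 | step 4 | 2-{[(4R)-7-(benzyloxy)-4-[4-(benzyloxy)phenyl]-6-bromo-5-methyl-4H-chromen-2-yl]oxy}-4,4,5,5-tetramethyl-1,3,2-dioxaborolane | Brc1c(OCc2ccccc2)cc2c(c1C)[C@@H](c1ccc(OCc3ccccc3)cc1)C=C(OB1OC(C)(C)C(C)(C)O1)O2
F3 | step 5 | (4R)-7-(benzyloxy)-4-[4-(benzyloxy)phenyl]-6-bromo-5-methylchroman-2-ol (both anomers) | Brc1c(OCc2ccccc2)cc2c(c1C)[C@@H](c1ccc(OCc3ccccc3)cc1)CC(O)O2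
F4 | step 5 | (4R)-7-(benzyloxy)-4-[4-(benzyloxy)phenyl]-6-bromo-2-methoxy-5-methylchromane (both anomers) | Brc1c(OCc2ccccc2)cc2c(c1C)[C@@H](c1ccc(OCc3ccccc3)cc1)CC(OC)O2
F5 | step 5 | [(4R)-7-(benzyloxy)-4-[4-(benzyloxy)phenyl]-2-methoxy-5-methylchroman-6-yl]lithium | [Li]c1c(OCc2ccccc2)cc2c(c1C)[C@@H](c1ccc(OCc3ccccc3)cc1)CC(OC)O2
F6 | step 5 | (4R)-7-(benzyloxy)-4-[4-(benzyloxy)phenyl]-2-methoxy-5-methylchromane-6-carbaldehyde | O=Cc1c(OCc2ccccc2)cc2c(c1C)[C@@H](c1ccc(OCc3ccccc3)cc1)CC(OC)O2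
F7 | step 5 | (4R)-7-(benzyloxy)-4-[4-(benzyloxy)phenyl]-2-hydroxy-5-methylchromane-6-carbaldehyde | O=Cc1c(OCc2ccccc2)cc2c(c1C)[C@@H](c1ccc(OCc3ccccc3)cc1)CC(O)O2
F8 | step 8 | (4R)-6-acetyl-7-(benzyloxy)-4-[4-(benzyloxy)phenyl]-5-methylchroman-2-one | CC(=O)c1c(OCc2ccccc2)cc2c(c1C)[C@@H](c1ccc(OCc3ccccc3)cc1)CC(=O)O2
F9 | step 8 | (4R)-7-(benzyloxy)-4-[4-(benzyloxy)phenyl]-5-methyl-6-{1-[(trimethylsilyl)oxy]ethenyl}chroman-2-one | C=C(O[Si](C)(C)C)c1c(OCc2ccccc2)cc2c(c1C)[C@@H](c1ccc(OCc3ccccc3)cc1)CC(=O)O2
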